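The route rests on disconnecting the C10–C20 bond of the 19,20-lactone. Because C7 bears oxygen and C10 lies para to it in ring B, ring B is carried as a 1-naphthol, and the C19 carboxyl on C4, which sits 1,3 to C10 across ring A, holds C20 as a halomethyl ester. In one operation the naphtholate attacks this carbon through C10, creating the quaternary C10 stereocentre, closing the δ-lactone and delivering the 5-en-7-one. The precursor is a 6-bromo-7-hydroxy tetrahydrophenanthrene (rings B and C aromatic, bromine blocking the ortho carbon C6) with a chloromethyl ester on C4, switched to the iodide in the flask.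

Key step: step 10

Remark: abietane numbering (C1–C20, rings A–C) is used for the tricyclic compounds, and "19,20-olide" means the lactone from the C19 carbonyl on C4 to the oxygen-bearing C20 on C10. In step 1 the ligand antipode is assumed to be the one that gives the (1S) ester.

**Step 1**
Reactants: 1 methyl 3-oxocyclohex-1-ene-1-carboxylate; 2 dimethylzinc; 3 triethylsilyl trifluoromethanesulfonate
Product: 5 methyl (1S)-1-methyl-3-[(triethylsilyl)oxy]cyclohex-2-ene-1-carboxylate, via methylzinc enolate 4 (not isolated)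
Conditions: Me2Zn (3 equiv), (CuOTf)2·C6H6 (2.5 mol%), chiral sulfonate-bearing imidazolinium salt pretreated with Ag2O (5 mol%), t-BuOMe, −30 °C; then Et3SiOTf, −30 → 0 °C
Reagents that add atoms: dimethylzinc (2), C[Zn]C; triethylsilyl trifluoromethanesulfonate (3), CC[Si](CC)(CC)OS(=O)(=O)C(F)(F)F
Why: Copper-catalysed asymmetric conjugate addition of a dialkylzinc to a cyclic γ-keto ester puts methyl on the ester-bearing carbon (β to the ketone), the chiral NHC–copper catalyst fixing the quaternary centre as (S), and silylation captures the zinc enolate with its double bond towards that centre.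

**Step 2**
Reactants: 5 methyl (1S)-1-methyl-3-[(triethylsilyl)oxy]cyclohex-2-ene-1-carboxylate; 6 tert-butyl bromoacetate
Product: 8 methyl (1S,2RS)-2-(2-tert-butoxy-2-oxoethyl)-1-methyl-3-oxocyclohexane-1-carboxylate, via ammonium enolate 7 (not isolated)
Conditions: BnMe3NF (anhydrous), 4 Å MS, THF, −20 → 25 °C
Reagents that add atoms: tert-butyl bromoacetate (6), CC(C)(C)OC(=O)CBr
Why: Fluoride-promoted regiospecific alkylation of a silyl enol ether (Kuwajima–Nakamura type) lets the naked enolate attack the reactive α-bromo ester only at the carbon fixed in step 1; the new centre may form as either epimer because it becomes sp2 in step 6.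

**Step 3**
Reactants: 9 1,2,4-trimethoxybenzene; 10 acetone
Product: 12 2-(2,3,6-trimethoxyphenyl)propan-2-ol, via aryllithium 11 (not isolated)
Conditions: n-BuLi, THF, 0 → 25 °C; acetone, −78 → 25 °C; aq. NH4Cl
Reagents that add atoms: acetone (10), CC(C)=O
Why: Directed ortho-metalation takes place at the ring carbon flanked by two methoxy groups and the aryllithium adds to the ketone.

**Step 4**
Reactants: 12 2-(2,3,6-trimethoxyphenyl)propan-2-ol
Product: 13 1,2,4-trimethoxy-3-(propan-2-yl)benzene
Conditions: Et3SiH, CF3CO2H, CH2Cl2, 0 → 25 °C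
Reagents that add atoms: none
Why: Ionic hydrogenation, in which the tertiary benzylic cation stabilised by two ortho methoxy groups is reduced by silane hydride.

**Step 5**
Reactants: 13 1,2,4-trimethoxy-3-(propan-2-yl)benzene; 8 methyl (1S,2RS)-2-(2-tert-butoxy-2-oxoethyl)-1-methyl-3-oxocyclohexane-1-carboxylate
Product: 16 methyl (1S,2RS,3RS)-2-(2-tert-butoxy-2-oxoethyl)-3-hydroxy-1-methyl-3-[2,3,5-trimethoxy-4-(propan-2-yl)phenyl]cyclohexane-1-carboxylate, via aryllithium 14 (not isolated), via arylcerium dichloride 15 (not isolated)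
Conditions: n-BuLi, TMEDA, Et2O, 0 → 25 °C (on 13); CeCl3, THF, −78 °C; then 8, −78 °C; aq. NH4Cl
Reagents that add atoms: none
Why: Directed ortho-metalation of 13 should occur at H-6 (the future C9), which lies next to the vicinal dimethoxy pair, has two further meta methoxy groups and is not buttressed by isopropyl, and the weakly basic organocerium (Imamoto addition) adds to the α-branched ketone instead of enolising it while both esters survive at −78 °C; the two new centres need no control because step 6 flattens them.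

**Step 6**
Reactants: 16 methyl (1S,2RS,3RS)-2-(2-tert-butoxy-2-oxoethyl)-3-hydroxy-1-methyl-3-[2,3,5-trimethoxy-4-(propan-2-yl)phenyl]cyclohexane-1-carboxylate
Product: 18 methyl (1S)-9-hydroxy-5,6,8-trimethoxy-1-methyl-7-(propan-2-yl)-1,2,3,4-tetrahydrophenanthrene-1-carboxylate, via unsaturated acid 17 (not isolated)
Conditions: CF3CO2H, CH2Cl2, 0 → 25 °C; evaporate; P2O5/MeSO3H (Eaton's reagent), 25 °C; ice
Reagents that add atoms: none
Why: Acid removes the tert-butyl group and dehydrates the benzylic carbinol, and intramolecular Friedel–Crafts acylation at C8 (the only free arene carbon, ortho and para to methoxy groups) followed by enolisation gives the 1-naphthol with rings B and C aromatic, the methyl ester and the C4 centre being untouched.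

**Step 7**
Reactants: 18 methyl (1S)-9-hydroxy-5,6,8-trimethoxy-1-methyl-7-(propan-2-yl)-1,2,3,4-tetrahydrophenanthrene-1-carboxylate
Product: 19 (1S)-9-hydroxy-5,6,8-trimethoxy-1-methyl-7-(propan-2-yl)-1,2,3,4-tetrahydrophenanthrene-1-carboxylic acid
Conditions: NaSEt, DMF, 70 °C; then aq. HCl
Reagents that add atoms: none
Why: SN2 demethylation by thiolate at the ester methyl carbon avoids the hindered neopentyl-type carbonyl, and aryl methyl ethers need far higher temperatures with this reagent.

**Step 8**
Reactants: 19 (1S)-9-hydroxy-5,6,8-trimethoxy-1-methyl-7-(propan-2-yl)-1,2,3,4-tetrahydrophenanthrene-1-carboxylic acid; 20 N-bromosuccinimide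
Product: 21 (1S)-10-bromo-9-hydroxy-5,6,8-trimethoxy-1-methyl-7-(propan-2-yl)-1,2,3,4-tetrahydrophenanthrene-1-carboxylic acid
Conditions: NBS (1.0 equiv), MeCN, −20 → 0 °C, dark
Reagents that add atoms: N-bromosuccinimide (20), O=C1CCC(=O)N1Br
Why: Electrophilic aromatic bromination ortho to the naphthol hydroxyl can only occur at C6, the single unsubstituted ring carbon.

**Step 9**
Reactants: 21 (1S)-10-bromo-9-hydroxy-5,6,8-trimethoxy-1-methyl-7-(propan-2-yl)-1,2,3,4-tetrahydrophenanthrene-1-carboxylic acid; 22 chloromethyl chlorosulfate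
Product: 23 chloromethyl (1S)-10-bromo-9-hydroxy-5,6,8-trimethoxy-1-methyl-7-(propan-2-yl)-1,2,3,4-tetrahydrophenanthrene-1-carboxylate
Conditions: Bu4NOH (1.0 equiv), MeOH; evaporate, dry (toluene azeotrope); ClCH2OSO2Cl, CH2Cl2, 0 °C
Reagents that add atoms: chloromethyl chlorosulfate (22), ClCOS(=O)(=O)Cl
Why: O-alkylation of a carboxylate by chloromethyl chlorosulfate (chlorosulfate leaves in preference to chloride) is made chemoselective by using one equivalent of base, which ionises only the carboxylic acid (several pKa units more acidic than the hindered bromonaphthol), so the naphthol stays protonated and inert.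

**Step 10**
Reactants: 23 chloromethyl (1S)-10-bromo-9-hydroxy-5,6,8-trimethoxy-1-methyl-7-(propan-2-yl)-1,2,3,4-tetrahydrophenanthrene-1-carboxylate
Product: 26 (4S,10S)-6-bromo-11,12,14-trimethoxy-7-oxoabieta-5,8,11,13-tetraen-19,20-olide, via iodomethyl ester 24 (not isolated), via potassium naphtholate 25 (not isolated)
Conditions: K2CO3 (3 equiv), KI (0.2 equiv), 18-crown-6 (0.2 equiv), MeCN, 40 °C, 23 added slowly to 0.005 M
Reagents that add atoms: none
Why: K2CO3 deprotonates the naphthol and iodide exchanges the chloride (Finkelstein), after which the ambident naphtholate attacks the CH2 carbon of the iodomethyl ester through C10, the carbon para to O7, in an SN2 displacement that forms C10–C20 and leaves ring B as the cross-conjugated 5-en-7-one. The closest known reaction type is the intramolecular para-C-alkylation of phenolates and naphtholates by tethered primary halides (dearomatising cyclisation), together with the known C-alkylation of enolates by acyloxymethyl halides. The δ-lactone ring (C4–C19–O–C20–C10–C5) closes 6-exo-tet, which requires the s-trans ester rotamer and the conformer with the carboxyl pseudo-axial on C4, both of which should be accessible. C10 is the only new stereocentre and is controlled by C4, because the three-atom tether can reach only the face of C10 on which the carboxyl sits, so C19 and C20 end up cis as in the bridged lactone of the target. The step needs C-attack at the para carbon C10 in preference to the ortho carbon C6 and cyclisation in preference to intermolecular O-alkylation; bromine makes C6 fully substituted and less nucleophilic, O7 cannot reach C20 within the molecule, and slow addition at high dilution suppresses bimolecular paths.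

**Step 11**
Reactants: 26 (4S,10S)-6-bromo-11,12,14-trimethoxy-7-oxoabieta-5,8,11,13-tetraen-19,20-olide
Product: 29 (4S,5R,10R)-11,12,14-trimethoxy-7-oxoabieta-8,11,13-trien-19,20-olide, via dienone 27 (not isolated), via lithium enolate 28 (not isolated)
Conditions: Li (4.4 equiv), t-BuOH (2 equiv), NH3/THF, −78 °C; isoprene; NH4Cl
Reagents that add atoms: none
Why: Dissolving-metal reduction first cleaves the vinylic C–Br bond and then adds two electrons to the aryl enone; the C5 carbanion should pyramidalise with C6 on the lactone side (one syn-axial hydrogen there against two on the carbocyclic side), so protonation on the opposite α face, axial to ring B (Stork-type), gives the trans A/B ketone, while the C7 enolate resists further reduction until the quench.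

**Step 12**
Reactants: 29 (4S,5R,10R)-11,12,14-trimethoxy-7-oxoabieta-8,11,13-trien-19,20-olide; 30 water
Product: 32 (4S,5R,10R)-11,14-dihydroxy-12-methoxy-7-oxoabieta-8,11,13-trien-19,20-olide, via quinone 31 (not isolated)
Conditions: (NH4)2Ce(NO3)6, MeCN/H2O, 0 °C; then aq. Na2S2O4, EtOAc, 25 °C
Reagents that add atoms: water (30), O
Why: Oxidative demethylation of the para-dimethoxy pair at C11/C14 by tetravalent cerium gives the 12-methoxy-11,14-quinone with its oxygen atoms taken from water, and dithionite reduces it to the hydroquinone without touching the ketone, the lactone or the three stereocentres.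

**Compound list**

1 | methyl 3-oxocyclohex-1-ene-1-carboxylate | COC(=O)C1=CC(=O)CCC1 | starting material
2 | dimethylzinc | C[Zn]C | starting material
3 | triethylsilyl trifluoromethanesulfonate | CC[Si](CC)(CC)OS(=O)(=O)C(F)(F)F | starting material
4 | methyl (1S)-1-methyl-3-[(methylzincio)oxy]cyclohex-2-ene-1-carboxylate (methylzinc enolate, not isolated) | C[Zn]OC1=C[C@@](C)(C(=O)OC)CCC1 | intermediate
5 | methyl (1S)-1-methyl-3-[(triethylsilyl)oxy]cyclohex-2-ene-1-carboxylate | CC[Si](CC)(CC)OC1=C[C@@](C)(C(=O)OC)CCC1 | intermediate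
6 | tert-butyl bromoacetate | CC(C)(C)OC(=O)CBr | starting material
7 | benzyltrimethylammonium (3S)-3-(methoxycarbonyl)-3-methylcyclohex-1-en-1-olate (ammonium enolate, not isolated) | C[N+](C)(C)Cc1ccccc1.[O-]C1=C[C@@](C)(C(=O)OC)CCC1 | intermediate
8 | methyl (1S,2RS)-2-(2-tert-butoxy-2-oxoethyl)-1-methyl-3-oxocyclohexane-1-carboxylate (C2 epimers) | O=C1CCC[C@](C)(C(=O)OC)C1CC(=O)OC(C)(C)C | intermediate
9 | 1,2,4-trimethoxybenzene | COc1ccc(OC)c(OC)c1 | starting material
10 | acetone | CC(C)=O | starting material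
11 | (2,3,6-trimethoxyphenyl)lithium (not isolated) | [Li]c1c(OC)ccc(OC)c1OC | intermediate
12 | 2-(2,3,6-trimethoxyphenyl)propan-2-ol | COc1ccc(OC)c(C(C)(C)O)c1OC | intermediate
13 | 1,2,4-trimethoxy-3-(propan-2-yl)benzene | COc1ccc(OC)c(C(C)C)c1OC | intermediate
14 | [2,3,5-trimethoxy-4-(propan-2-yl)phenyl]lithium (not isolated) | [Li]c1cc(OC)c(C(C)C)c(OC)c1OC | intermediate
15 | dichloro[2,3,5-trimethoxy-4-(propan-2-yl)phenyl]cerium (not isolated) | Cl[Ce](Cl)c1cc(OC)c(C(C)C)c(OC)c1OC | intermediate
16 | methyl (1S,2RS,3RS)-2-(2-tert-butoxy-2-oxoethyl)-3-hydroxy-1-methyl-3-[2,3,5-trimethoxy-4-(propan-2-yl)phenyl]cyclohexane-1-carboxylate (diastereomer mixture at C2 and C3) | OC1(c2cc(OC)c(C(C)C)c(OC)c2OC)CCC[C@](C)(C(=O)OC)C1CC(=O)OC(C)(C)C | intermediate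
17 | 2-{(6S)-6-(methoxycarbonyl)-6-methyl-2-[2,3,5-trimethoxy-4-(propan-2-yl)phenyl]cyclohex-1-en-1-yl}acetic acid (not isolated) | OC(=O)CC1=C(c2cc(OC)c(C(C)C)c(OC)c2OC)CCC[C@]1(C)C(=O)OC | intermediate
18 | methyl (1S)-9-hydroxy-5,6,8-trimethoxy-1-methyl-7-(propan-2-yl)-1,2,3,4-tetrahydrophenanthrene-1-carboxylate | COc1c(OC)c2c(c(OC)c1C(C)C)c(O)cc3c2CCC[C@]3(C)C(=O)OC | intermediate
19 | (1S)-9-hydroxy-5,6,8-trimethoxy-1-methyl-7-(propan-2-yl)-1,2,3,4-tetrahydrophenanthrene-1-carboxylic acid | COc1c(OC)c2c(c(OC)c1C(C)C)c(O)cc3c2CCC[C@]3(C)C(=O)O | intermediate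
20 | N-bromosuccinimide | O=C1CCC(=O)N1Br | starting material
21 | (1S)-10-bromo-9-hydroxy-5,6,8-trimethoxy-1-methyl-7-(propan-2-yl)-1,2,3,4-tetrahydrophenanthrene-1-carboxylic acid | COc1c(OC)c2c(c(OC)c1C(C)C)c(O)c(Br)c3c2CCC[C@]3(C)C(=O)O | intermediate
22 | chloromethyl chlorosulfate | ClCOS(=O)(=O)Cl | starting material
23 | chloromethyl (1S)-10-bromo-9-hydroxy-5,6,8-trimethoxy-1-methyl-7-(propan-2-yl)-1,2,3,4-tetrahydrophenanthrene-1-carboxylate (6-bromo-7-naphthol with C4 chloromethyl ester in abietane numbering) | COc1c(OC)c2c(c(OC)c1C(C)C)c(O)c(Br)c3c2CCC[C@]3(C)C(=O)OCCl | intermediate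
24 | iodomethyl (1S)-10-bromo-9-hydroxy-5,6,8-trimethoxy-1-methyl-7-(propan-2-yl)-1,2,3,4-tetrahydrophenanthrene-1-carboxylate (not isolated) | COc1c(OC)c2c(c(OC)c1C(C)C)c(O)c(Br)c3c2CCC[C@]3(C)C(=O)OCI | intermediate
25 | potassium (1S)-10-bromo-1-[(iodomethoxy)carbonyl]-5,6,8-trimethoxy-1-methyl-7-(propan-2-yl)-1,2,3,4-tetrahydrophenanthren-9-olate (not isolated) | COc1c(OC)c2c(c(OC)c1C(C)C)c([O-])c(Br)c3c2CCC[C@]3(C)C(=O)OCI.[K+] | intermediate
26 | (4S,10S)-6-bromo-11,12,14-trimethoxy-7-oxoabieta-5,8,11,13-tetraen-19,20-olide (C19 and C20 cis on ring A) | COc1c(OC)c2c(c(OC)c1C(C)C)C(=O)C(Br)=C1[C@]23CCC[C@]1(C)C(=O)OC3 | intermediate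
27 | (4S,10R)-11,12,14-trimethoxy-7-oxoabieta-5,8,11,13-tetraen-19,20-olide (not isolated) | COc1c(OC)c2c(c(OC)c1C(C)C)C(=O)C=C1[C@]23CCC[C@]1(C)C(=O)OC3 | intermediate
28 | lithium C7 enolate of 29, (4S,5R,10R), C6=C7–OLi (not isolated) | COc1c(OC)c2c(c(OC)c1C(C)C)C(O[Li])=C[C@@H]1[C@]23CCC[C@]1(C)C(=O)OC3 | intermediate
29 | (4S,5R,10R)-11,12,14-trimethoxy-7-oxoabieta-8,11,13-trien-19,20-olide (5α-H, trans A/B) | COc1c(OC)c2c(c(OC)c1C(C)C)C(=O)C[C@@H]1[C@]23CCC[C@]1(C)C(=O)OC3 | intermediate
30 | water | O | starting material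
31 | (4S,5R,10R)-12-methoxy-7,11,14-trioxoabieta-8,12-dien-19,20-olide (11,14-quinone, not isolated) | CC(C)C1=C(OC)C(=O)C2=C(C1=O)C(=O)C[C@@H]1[C@]23CCC[C@]1(C)C(=O)OC3 | intermediate
32 | (4S,5R,10R)-11,14-dihydroxy-12-methoxy-7-oxoabieta-8,11,13-trien-19,20-olide | COc1c(O)c2c(c(O)c1C(C)C)C(=O)C[C@@H]1[C@]23CCC[C@]1(C)C(=O)OC3 | target

**Step count**

Total steps: 12. Longest linear sequence: 10 steps (steps 1, 2 and 5–12; the arene branch, steps 3, 4 and 5–12, is equally long).

**Steps most likely to fail**

Step 10. An acyloxymethyl halide has not been used as the electrophile in this kind of closure. Attack through the brominated ortho carbon C6, intermolecular O-alkylation or base-induced hydrolysis of the halomethyl ester may outrun closure at C10. The fallback changes the polarity of activation and sets out from 23. The naphthol is silylated (t-BuMe2SiOTf, 2,6-lutidine, CH2Cl2, −78 °C) to chloromethyl (1S)-10-bromo-9-[(tert-butyldimethylsilyl)oxy]-5,6,8-trimethoxy-1-methyl-7-(propan-2-yl)-1,2,3,4-tetrahydrophenanthrene-1-carboxylate F1. AgOTf with 2,6-di-tert-butyl-4-methylpyridine in CH2Cl2 at −40 °C then abstracts chloride, and the acyloxymethyl cation equivalent should be attacked by C10, para to the silyloxy group, in an ipso Friedel–Crafts closure. Loss of the silyl group from oxygen gives 26, where the route is rejoined.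

Step 11. The two faces of C5 differ only by one syn-axial hydrogen, so facial selectivity in the protonation may be poor, and some over-reduction of the ketone is possible. The fallback replaces substrate control by hydroxyl direction and sets out from 26. Palladium-catalysed formate reduction (Pd(OAc)2, PPh3, HCO2H, Et3N, DMF, 60 °C) removes bromine and gives 27, here isolated. Luche reduction (NaBH4, CeCl3·7H2O, MeOH, −40 °C) should give the separable allylic alcohols (4S,7R,10R)-7-hydroxy-11,12,14-trimethoxyabieta-5,8,11,13-tetraen-19,20-olide F2 (hydroxyl on the α face) and its (7S) epimer (4S,7S,10R)-7-hydroxy-11,12,14-trimethoxyabieta-5,8,11,13-tetraen-19,20-olide F3. Directed hydrogenation of F2 ([Ir(cod)(PCy3)(py)]PF6, H2, CH2Cl2) should deliver hydrogen to the α face of C5=C6 and give (4S,5R,7R,10R)-7-hydroxy-11,12,14-trimethoxyabieta-8,11,13-trien-19,20-olide F4. Dess–Martin periodinane oxidises F4 to 29, where the route is rejoined; the same oxidant returns F3 to 27 for recycling.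

Step 5. Proton transfer from the α-branched ketone to the aryl organometallic, or incomplete regiocontrol in the second arene lithiation, may spoil the addition. The fallback replaces carbonyl addition by cross-coupling and sets out from 8 and 13. KHMDS and PhNTf2 (THF, −78 °C) convert 8 into the less substituted enol triflate methyl (1S,2RS)-2-(2-tert-butoxy-2-oxoethyl)-1-methyl-3-{[(trifluoromethyl)sulfonyl]oxy}cyclohex-3-ene-1-carboxylate F5. Lithiation of 13 as in step 5, quenching with B(OiPr)3, aq. HCl and crystallisation (which also removes any regioisomer) give [2,3,5-trimethoxy-4-(propan-2-yl)phenyl]boronic acid F6. Suzuki–Miyaura coupling (Pd(PPh3)4, K3PO4, dioxane/H2O, 80 °C) gives methyl (1S,2RS)-2-(2-tert-butoxy-2-oxoethyl)-1-methyl-3-[2,3,5-trimethoxy-4-(propan-2-yl)phenyl]cyclohex-3-ene-1-carboxylate F7. Under the conditions of step 6, F7 should lose isobutene, cyclise at C8 and aromatise to 18, where the route is rejoined.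

**Further compounds**

F1 | step 10 | chloromethyl (1S)-10-bromo-9-[(tert-butyldimethylsilyl)oxy]-5,6,8-trimethoxy-1-methyl-7-(propan-2-yl)-1,2,3,4-tetrahydrophenanthrene-1-carboxylate | COc1c(OC)c2c(c(OC)c1C(C)C)c(O[Si](C)(C)C(C)(C)C)c(Br)c3c2CCC[C@]3(C)C(=O)OCCl
F2 | step 11 | (4S,7R,10R)-7-hydroxy-11,12,14-trimethoxyabieta-5,8,11,13-tetraen-19,20-olide | COc1c(OC)c2c(c(OC)c1C(C)C)[C@H](O)C=C1[C@]23CCC[C@]1(C)C(=O)OC3
F3 | step 11 | (4S,7S,10R)-7-hydroxy-11,12,14-trimethoxyabieta-5,8,11,13-tetraen-19,20-olide | COc1c(OC)c2c(c(OC)c1C(C)C)[C@@H](O)C=C1[C@]23CCC[C@]1(C)C(=O)OC3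
F4 | step 11 | (4S,5R,7R,10R)-7-hydroxy-11,12,14-trimethoxyabieta-8,11,13-trien-19,20-olide | COc1c(OC)c2c(c(OC)c1C(C)C)[C@H](O)C[C@@H]1[C@]23CCC[C@]1(C)C(=O)OC3
F5 | step 5 | methyl (1S,2RS)-2-(2-tert-butoxy-2-oxoethyl)-1-methyl-3-{[(trifluoromethyl)sulfonyl]oxy}cyclohex-3-ene-1-carboxylate | FC(F)(F)S(=O)(=O)OC1=CCC[C@](C)(C(=O)OC)C1CC(=O)OC(C)(C)C
F6 | step 5 | [2,3,5-trimethoxy-4-(propan-2-yl)phenyl]boronic acid | OB(O)c1cc(OC)c(C(C)C)c(OC)c1OC
F7 | step 5 | methyl (1S,2RS)-2-(2-tert-butoxy-2-oxoethyl)-1-methyl-3-[2,3,5-trimethoxy-4-(propan-2-yl)phenyl]cyclohex-3-ene-1-carboxylate | COc1cc(C2=CCC[C@](C)(C(=O)OC)C2CC(=O)OC(C)(C)C)c(OC)c(OC)c1C(C)C
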